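Target in the dusk run levels off near 41.0 % of the substrate charged at its last reading, although substrate is the limiting reagent of the dusk charge. You want to know what stops it, because that tells you what the target charged to the summer flask will do.

common to all: free catalyst 0.00400 M

|  | substrate | partner | target | time |
|---|---|---|---|---|
| dusk | 0.0500 M | 0.0600 M |  |  |
| midnight | 0.0250 M | 0.0350 M |  |  |
| winter | 0.150 M | 0.0600 M |  |  |
| dawn | 0.0500 M | 0.0900 M |  |  |
| summer | 0.0500 M | 0.0600 M | 0.0150 M | 3.9 h |

| dusk run: time / h | dusk run: [target] / M | midnight run: time / h | midnight run: [target] / M | winter run: time / h | winter run: [target] / M | dawn run: time / h | dawn run: [target] / M |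
|---|---|---|---|---|---|---|---|
| 0.78 | 0.0149 | 0.78 | 0.0053 | 0.78 | 0.0341 | 0.78 | 0.0178 |
| 1.6 | 0.0179 | 1.6 | 0.0070 | 1.6 | 0.0408 | 1.6 | 0.0210 |
| 2.3 | 0.0196 | 2.3 | 0.0081 | 2.3 | 0.0428 | 2.3 | 0.0209 |
| 3.1 | 0.0198 | 3.1 | 0.0083 | 3.1 | 0.0431 | 3.1 | 0.0219 |
| 3.9 | 0.0205 | 3.9 | 0.0087 | 3.9 | 0.0437 | 3.9 | 0.0214 |

(each reading ± 3 × 10⁻⁴ M)

- Overall: substrate + partner -> target, with free catalyst as catalyst.
- Constant volume, constant temperature.
- An order is taken over about fifteen percent of the charge, up and down.
- A share of target counts the target that was charged too.

* the exponent of [substrate] in the starting rate at the charge of the dusk run (at the point where two percent of the substrate have become target) (one fixed amount of target, the same in the runs compared)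
* the exponent of [partner] in the starting rate at the charge of the dusk run (at the point where two percent of the substrate have become target)
* target in the summer run at 3.9 h, as a share of the substrate charged

1. Turn the question round and ask what the readings would have to show if the flask stopped at a balance of the overall reaction. The dusk run gives 17.6 /M, and this is the stopping quotient: the last target reading divided by the substrate and the partner that the overall equation leaves at that reading.

2. A balance at one temperature needs one quotient, whatever the charge. The midnight run gives 20.3 /M, the winter run 25.2 /M and the dawn run 10.9 /M. Winter's reading is 2.31 times dawn's, while one standard deviation on dawn's last reading leaves its quotient at 11.2 /M. So these runs stand far from the single quotient a balance requires.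

3. Now solve the summer flask at both ends. It has the dusk charge plus target. If it held dusk's quotient, target would end at 58.1 % of the substrate charged. If the charged target changed nothing, summer would make what dusk made and end at 71.0 %, which is higher. The spread of quotients favours this second end, so I commit to 71.0 %.

4. The forecast gave 0.87 (0.7 to 1.05) for the substrate order, 0.92 (0.7 to 1.15) for the partner order, and 69 % (58 % to 73 %) for summer, against my 71.0 %. Its grounds: “That points to the catalyst dying, mainly along a partner-linked path, rather than to equilibrium.”

5. The flask gives 1.1 for the substrate order, 1.0 for the partner order and 70.7 % for summer. The substrate order is higher than forecast, and the other two fall inside the forecast's ranges.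

    2 free catalyst ⇌ catalyst dimer, settled at all times (8170 /M)
    catalyst dimer + substrate + partner → target + catalyst dimer (7524 /M²/h)
    free catalyst + partner → spent catalyst + partner (130.0 /M/h)
    partner → lost reagent (0.4680 /h)

Put the summer result into the stopping quotient and you get 30.0 /M, higher than dusk's reading of 17.6 /M, so the summer run went past the quotient at which dusk stood. Target in the summer run at 3.9 h is held down because free catalyst turns into spent catalyst in the presence of partner. With that step taken away, the summer run reaches 86.6 % instead of 70.7 %, a gain of 16 percentage points.

Readings and results come from a simulation with made-up constants.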